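**Retrosynthetic overview**

1. Target 25 ⇐ acylation of the secondary OH of diol 23 ⇐ hydroxyl-directed reduction of β-hydroxy ketone 21 ⇐ silyl ether 20 (trans-fused ring A/ring B ketone).
2. 20 ⇐ dienal 19 by rhodium hydroacylation, which makes the C4–C5 bond and closes ring B (cycloheptene) last. The strategy rests on the β,γ-unsaturated unit C4(O)–C5H2–C6(CH3)=C7H of ring B, the imprint of an acyl group delivered to the far end of a 1,3-diene.
3. 19 ⇐ ester 12 (allyl → (E)-3-methylbuta-1,3-dienyl, CO2Me → CHO) ⇐ cyclopentene ester 10 by conjugate methylation (quaternary C8a, CH3 syn to OSiEt3).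
4. 10 ⇐ β-keto ester 7 (enol triflate, allyl coupling) ⇐ diazo keto ester 6 by rhodium carbene C–H insertion with retention, which makes ring A (cyclopentane) first and fixes the C3 carbinol centre.
5. 6 ⇐ (S)-2-isopropyloxirane 1 + methyl acetoacetate 2 (dianion alkylation, silylation, diazo transfer).

Key step: step 13

Assumption: (S)-2-isopropyloxirane is taken as a commercial, enantiopure reagent (it is also the product of hydrolytic kinetic resolution of the racemic epoxide). Atom numbers C1–C8a follow azulene numbering of the target.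

**Route**

Step 1
Reactants: 1 (S)-2-isopropyloxirane; 2 methyl acetoacetate
Product: 4 methyl (6R)-6-hydroxy-7-methyl-3-oxooctanoate, via acetoacetate dianion 3 (not isolated)
Conditions: NaH, THF, 0 °C; n-BuLi, 0 °C; then 1, 0 °C → rt; aq NH4Cl
Reagents that add atoms: none
Why: Alkylation of the acetoacetate dianion at its terminal carbon by SN2 opening of the epoxide at the unsubstituted CH2 leaves the C–O stereocentre of 1 untouched, so 4 carries the same spatial arrangement (the descriptor becomes R only because the priorities change).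

Step 2
Reactants: 4 methyl (6R)-6-hydroxy-7-methyl-3-oxooctanoate
Product: 5 methyl (6R)-7-methyl-3-oxo-6-(triethylsilyloxy)octanoate
Conditions: Et3SiCl, imidazole, DMF, 0 °C → rt
Reagents that add atoms: chlorotriethylsilane, CC[Si](Cl)(CC)CC
Why: Imidazole-promoted silylation of the secondary alcohol masks the hydroxyl before the carbene chemistry and installs the silyl ether that is kept up to step 14.

Step 3
Reactants: 5 methyl (6R)-7-methyl-3-oxo-6-(triethylsilyloxy)octanoate
Product: 6 methyl (6R)-2-diazo-7-methyl-3-oxo-6-(triethylsilyloxy)octanoate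
Conditions: p-ABSA, Et3N, MeCN, 0 °C → rt
Reagents that add atoms: 4-acetamidobenzenesulfonyl azide (p-ABSA), CC(=O)Nc1ccc(cc1)S(=O)(=O)N=[N+]=[N-]
Why: Regitz diazo transfer from the sulfonyl azide to the doubly activated methylene of the β-keto ester.

Step 4
Reactants: 6 methyl (6R)-2-diazo-7-methyl-3-oxo-6-(triethylsilyloxy)octanoate
Product: 7 methyl (2R)-2-isopropyl-5-oxo-2-(triethylsilyloxy)cyclopentane-1-carboxylate (C1 epimers and enol)
Conditions: Rh2(OAc)4 (1 mol %), CH2Cl2, 40 °C
Reagents that add atoms: none
Why: Rhodium carbenoid 1,5-C–H insertion: the electrophilic carbene inserts in a concerted three-centre fashion into the methine C–H bond activated by the silyloxy oxygen, so ring A forms with retention at the carbinol carbon (now the fully substituted C(OSiEt3)(i-Pr) centre, R), while the ester-bearing carbon is an enolisable centre that becomes sp2 in step 5.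

Step 5
Reactants: 7 methyl (2R)-2-isopropyl-5-oxo-2-(triethylsilyloxy)cyclopentane-1-carboxylate
Product: 8 methyl (5R)-5-isopropyl-5-(triethylsilyloxy)-2-(trifluoromethylsulfonyloxy)cyclopent-1-ene-1-carboxylate
Conditions: Tf2O, i-Pr2NEt, CH2Cl2, −78 °C
Reagents that add atoms: trifluoromethanesulfonic anhydride, O=S(=O)(OS(=O)(=O)C(F)(F)F)C(F)(F)F
Why: O-Sulfonylation of the amine-generated β-keto ester enolate at low temperature should give the cyclic enol triflate without β-elimination of the silyloxy group.

Step 6
Reactants: 8 methyl (5R)-5-isopropyl-5-(triethylsilyloxy)-2-(trifluoromethylsulfonyloxy)cyclopent-1-ene-1-carboxylate; 9 allyltributylstannane (CH2=CHCH2SnBu3)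
Product: 10 methyl (5R)-2-allyl-5-isopropyl-5-(triethylsilyloxy)cyclopent-1-ene-1-carboxylate
Conditions: Pd(PPh3)4 (5 mol %), LiCl, THF, 65 °C
Reagents that add atoms: none
Why: Stille coupling, in which zerovalent palladium adds oxidatively into the vinyl C–OTf bond, the allyl group is transferred from tin and reductive elimination gives the 2-allyl enoate, the remote stereocentre being untouched.

Step 7
Reactants: 10 methyl (5R)-2-allyl-5-isopropyl-5-(triethylsilyloxy)cyclopent-1-ene-1-carboxylate
Product: 12 methyl (1R,2R,5R)-2-allyl-5-isopropyl-2-methyl-5-(triethylsilyloxy)cyclopentane-1-carboxylate, via silyl ketene acetal 11 (not isolated)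
Conditions: MeLi, CuI, Et2O, 0 °C (Me2CuLi); then 10, Me3SiCl, THF, −78 → −20 °C; then NaOMe, MeOH, −20 °C → rt
Reagents that add atoms: lithium dimethylcuprate, [Li+].C[Cu-]C
Why: Chlorosilane-accelerated organocuprate 1,4-addition to the β,β-disubstituted enoate, in which the methyl group should enter the β-carbon on the ring face opposite the branched isopropyl group of the neighbouring fully substituted carbon (that is, syn to the slimmer O–SiEt3 substituent) and so set the quaternary carbon (R), after which methanolysis of 11 under equilibrating NaOMe conditions should place the ester trans to isopropyl and allyl (R).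

Step 8
Reactants: 12 methyl (1R,2R,5R)-2-allyl-5-isopropyl-2-methyl-5-(triethylsilyloxy)cyclopentane-1-carboxylate
Product: 14 methyl (1R,2R,5R)-5-isopropyl-2-methyl-2-(2-oxoethyl)-5-(triethylsilyloxy)cyclopentane-1-carboxylate, via ozonide 13 (not isolated)
Conditions: O3, CH2Cl2, −78 °C; then PPh3, −78 °C → rt
Reagents that add atoms: ozone, [O-][O+]=O
Why: Criegee ozonolysis of the only C=C bond and reductive cleavage of the ozonide by PPh3 shorten the allyl group to the CH2CHO arm without touching any stereocentre.

Step 9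
Reactants: 14 methyl (1R,2R,5R)-5-isopropyl-2-methyl-2-(2-oxoethyl)-5-(triethylsilyloxy)cyclopentane-1-carboxylate; 15 isopropenylmagnesium bromide (CH2=C(CH3)MgBr)
Product: 16 methyl (1R,2R,5R)-2-(2-hydroxy-3-methylbut-3-enyl)-5-isopropyl-2-methyl-5-(triethylsilyloxy)cyclopentane-1-carboxylate (carbinol epimers)
Conditions: THF, −78 °C; aq NH4Cl
Reagents that add atoms: none
Why: Grignard 1,2-addition should be chemoselective for the unhindered aldehyde over the methyl ester flanked by two fully substituted carbons, and the new carbinol centre, formed without control, is destroyed in step 10.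

Step 10
Reactants: 16 methyl (1R,2R,5R)-2-(2-hydroxy-3-methylbut-3-enyl)-5-isopropyl-2-methyl-5-(triethylsilyloxy)cyclopentane-1-carboxylate
Product: 17 methyl (1R,2R,5R)-5-isopropyl-2-methyl-2-[(1E)-3-methylbuta-1,3-dienyl]-5-(triethylsilyloxy)cyclopentane-1-carboxylate
Conditions: Martin sulfurane, Ph2S[OC(CF3)2Ph]2, CH2Cl2, 0 °C → rt
Reagents that add atoms: none
Why: Dehydration with Martin sulfurane, in which the alkoxysulfonium ion of the secondary allylic alcohol can lose only the hydrogens of the ring-bound CH2 and anti elimination should give the conjugated diene with the ring and the isopropenyl group trans (E).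

Step 11
Reactants: 17 methyl (1R,2R,5R)-5-isopropyl-2-methyl-2-[(1E)-3-methylbuta-1,3-dienyl]-5-(triethylsilyloxy)cyclopentane-1-carboxylate
Product: 18 [(1S,2R,5R)-2-isopropyl-5-methyl-5-[(1E)-3-methylbuta-1,3-dienyl]-2-(triethylsilyloxy)cyclopentyl]methanol
Conditions: i-Bu2AlH, CH2Cl2, −78 → 0 °C; aq potassium sodium tartrate
Reagents that add atoms: none
Why: Hydride reduction of the hindered methyl ester to the primary alcohol, the diene and the tertiary silyl ether being inert to i-Bu2AlH.

Step 12
Reactants: 18 [(1S,2R,5R)-2-isopropyl-5-methyl-5-[(1E)-3-methylbuta-1,3-dienyl]-2-(triethylsilyloxy)cyclopentyl]methanol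
Product: 19 (1R,2R,5R)-2-isopropyl-5-methyl-5-[(1E)-3-methylbuta-1,3-dienyl]-2-(triethylsilyloxy)cyclopentane-1-carbaldehyde (OSiEt3, CHO and CH3 on one ring face; isopropyl, H and dienyl on the other)
Conditions: Dess–Martin periodinane, NaHCO3, CH2Cl2, 0 °C → rt
Reagents that add atoms: none
Why: Dess–Martin oxidation under buffered, non-enolising conditions should give the aldehyde without epimerising the α-carbon or eliminating the β-silyloxy group.

Step 13
Reactants: 19 (1R,2R,5R)-2-isopropyl-5-methyl-5-[(1E)-3-methylbuta-1,3-dienyl]-2-(triethylsilyloxy)cyclopentane-1-carbaldehyde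
Product: 20 (3R,3aR,8aR)-3-isopropyl-6,8a-dimethyl-3-(triethylsilyloxy)-1,2,3,3a,8,8a-hexahydroazulen-4(5H)-one (trans-fused)
Conditions: [Rh(dppe)]ClO4 (10 mol %, from [Rh(nbd)(dppe)]ClO4 and H2; dppe = 1,2-bis(diphenylphosphino)ethane, nbd = norbornadiene), ClCH2CH2Cl, 65 °C
Reagents that add atoms: none
Why: Cationic monovalent rhodium adds oxidatively into the formyl C–H bond to give a trivalent acyl rhodium hydride, the hydride moves to C8 (product numbering, the diene carbon bound to the quaternary carbon) to leave an acyl π-allyl rhodium species, the metal is relayed along the allyl unit to the CH2 terminus (C5), and C–C reductive elimination there joins C4 to C5 and returns monovalent rhodium. The closest known reaction is the intramolecular hydroacylation of 4,6-dienals to cyclohept-3-enones with the same [Rh(dppe)]+ catalyst, and 19 is such a 4,6-dienal. Ring B is closed in a formally 7-endo mode (acyl transfer to the far diene terminus), which is why the olefin ends at C6(CH3)=C7H, out of conjugation with the C4 ketone, with no regioisomeric olefin available from this pathway. No stereocentre is formed, and the three existing ones, fixed in steps 4 and 7, are not at risk because the medium is neutral and aprotic, so the ring-fusion hydrogen at C3a should stay trans to the C8a methyl group. The step needs seven-membered closure to win over five-membered closure and over decarbonylation: CHO and dienyl are trans on ring A, so reductive elimination at the inner allyl carbon would have to form a strained trans-fused bicyclo[3.3.0]octanone whereas the outer terminus gives the unstrained trans-fused hydroazulenone, and the chelating diphosphine should hold the acyl hydride together long enough for insertion to outrun CO loss.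

Step 14
Reactants: 20 (3R,3aR,8aR)-3-isopropyl-6,8a-dimethyl-3-(triethylsilyloxy)-1,2,3,3a,8,8a-hexahydroazulen-4(5H)-one
Product: 21 (3R,3aR,8aR)-3-hydroxy-3-isopropyl-6,8a-dimethyl-1,2,3,3a,8,8a-hexahydroazulen-4(5H)-one
Conditions: HF·pyridine, THF/pyridine, 0 °C → rt
Reagents that add atoms: none
Why: Fluoride-assisted cleavage of the Si–O bond under buffered acidic conditions should free the tertiary alcohol without retro-aldol cleavage, dehydration or migration of the β,γ-double bond.

Step 15
Reactants: 21 (3R,3aR,8aR)-3-hydroxy-3-isopropyl-6,8a-dimethyl-1,2,3,3a,8,8a-hexahydroazulen-4(5H)-one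
Product: 23 (3R,3aS,4S,8aR)-3-isopropyl-6,8a-dimethyl-1,2,3,3a,4,5,8,8a-octahydroazulene-3,4-diol, via alkoxydiacetoxyborohydride 22 (not isolated)
Conditions: Me4NBH(OAc)3, MeCN/AcOH (1:1), −30 → 0 °C; aq potassium sodium tartrate
Reagents that add atoms: none
Why: Evans–Saksena reduction, in which the tertiary hydroxyl exchanges with an acetate on boron to give 22 and hydride is delivered intramolecularly through a six-membered chair transition state to the ketone face that carries this oxygen, so the new carbinol hydrogen is cis and the new hydroxyl trans to the tertiary OH across the ring-fusion carbon (1,3-anti diol, 4S).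

Step 16
Reactants: 23 (3R,3aS,4S,8aR)-3-isopropyl-6,8a-dimethyl-1,2,3,3a,4,5,8,8a-octahydroazulene-3,4-diol; 24 3,4-dimethoxybenzoyl chloride
Product: 25 (3R,3aS,4S,8aR)-3-hydroxy-3-isopropyl-6,8a-dimethyl-1,2,3,3a,4,5,8,8a-octahydroazulen-4-yl 3,4-dimethoxybenzoate (target)
Conditions: Et3N, DMAP (cat.), CH2Cl2, 0 °C → rt
Reagents that add atoms: none
Why: DMAP-catalysed acyl transfer from the acid chloride should esterify only the secondary alcohol, the tertiary hydroxyl being too hindered.

**Compound list**

1 | (S)-2-isopropyloxirane | CC(C)[C@H]1CO1 | starting material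
2 | methyl acetoacetate | COC(=O)CC(C)=O | starting material
3 | sodium lithium dianion of methyl acetoacetate | [Na+].[Li+].COC(=O)[CH-]C(=O)[CH2-] | intermediate
4 | methyl (6R)-6-hydroxy-7-methyl-3-oxooctanoate | COC(=O)CC(=O)CC[C@@H](O)C(C)C | intermediate
5 | methyl (6R)-7-methyl-3-oxo-6-(triethylsilyloxy)octanoate | COC(=O)CC(=O)CC[C@@H](O[Si](CC)(CC)CC)C(C)C | intermediate
6 | methyl (6R)-2-diazo-7-methyl-3-oxo-6-(triethylsilyloxy)octanoate | COC(=O)C(=[N+]=[N-])C(=O)CC[C@@H](O[Si](CC)(CC)CC)C(C)C | intermediate
7 | methyl (2R)-2-isopropyl-5-oxo-2-(triethylsilyloxy)cyclopentane-1-carboxylate (C1 epimers and enol) | COC(=O)C1C(=O)CC[C@@]1(O[Si](CC)(CC)CC)C(C)C | intermediate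
8 | methyl (5R)-5-isopropyl-5-(triethylsilyloxy)-2-(trifluoromethylsulfonyloxy)cyclopent-1-ene-1-carboxylate | COC(=O)C1=C(OS(=O)(=O)C(F)(F)F)CC[C@@]1(O[Si](CC)(CC)CC)C(C)C | intermediate
9 | allyltributylstannane | C=CC[Sn](CCCC)(CCCC)CCCC | starting material
10 | methyl (5R)-2-allyl-5-isopropyl-5-(triethylsilyloxy)cyclopent-1-ene-1-carboxylate | COC(=O)C1=C(CC=C)CC[C@@]1(O[Si](CC)(CC)CC)C(C)C | intermediate
11 | methyl trimethylsilyl ketene acetal of 12 (exocyclic C=C at the ester-bearing carbon) | COC(O[Si](C)(C)C)=C1[C@@](C)(CC=C)CC[C@@]1(O[Si](CC)(CC)CC)C(C)C | intermediate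
12 | methyl (1R,2R,5R)-2-allyl-5-isopropyl-2-methyl-5-(triethylsilyloxy)cyclopentane-1-carboxylate | C=CC[C@@]1(C)CC[C@@](O[Si](CC)(CC)CC)(C(C)C)[C@@H]1C(=O)OC | intermediate
13 | 1,2,4-trioxolane (ozonide) of the allyl group of 12 | C1OC(C[C@@]2(C)CC[C@@](O[Si](CC)(CC)CC)(C(C)C)[C@@H]2C(=O)OC)OO1 | intermediate
14 | methyl (1R,2R,5R)-5-isopropyl-2-methyl-2-(2-oxoethyl)-5-(triethylsilyloxy)cyclopentane-1-carboxylate | O=CC[C@@]1(C)CC[C@@](O[Si](CC)(CC)CC)(C(C)C)[C@@H]1C(=O)OC | intermediate
15 | isopropenylmagnesium bromide | C=C(C)[Mg]Br | starting material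
16 | methyl (1R,2R,5R)-2-(2-hydroxy-3-methylbut-3-enyl)-5-isopropyl-2-methyl-5-(triethylsilyloxy)cyclopentane-1-carboxylate (carbinol epimers) | C=C(C)C(O)C[C@@]1(C)CC[C@@](O[Si](CC)(CC)CC)(C(C)C)[C@@H]1C(=O)OC | intermediate
17 | methyl (1R,2R,5R)-5-isopropyl-2-methyl-2-[(1E)-3-methylbuta-1,3-dienyl]-5-(triethylsilyloxy)cyclopentane-1-carboxylate | C=C(C)/C=C/[C@@]1(C)CC[C@@](O[Si](CC)(CC)CC)(C(C)C)[C@@H]1C(=O)OC | intermediate
18 | [(1S,2R,5R)-2-isopropyl-5-methyl-5-[(1E)-3-methylbuta-1,3-dienyl]-2-(triethylsilyloxy)cyclopentyl]methanol | C=C(C)/C=C/[C@@]1(C)CC[C@@](O[Si](CC)(CC)CC)(C(C)C)[C@@H]1CO | intermediate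
19 | (1R,2R,5R)-2-isopropyl-5-methyl-5-[(1E)-3-methylbuta-1,3-dienyl]-2-(triethylsilyloxy)cyclopentane-1-carbaldehyde | C=C(C)/C=C/[C@@]1(C)CC[C@@](O[Si](CC)(CC)CC)(C(C)C)[C@@H]1C=O | intermediate
20 | (3R,3aR,8aR)-3-isopropyl-6,8a-dimethyl-3-(triethylsilyloxy)-1,2,3,3a,8,8a-hexahydroazulen-4(5H)-one | CC1=CC[C@@]2(C)CC[C@@](O[Si](CC)(CC)CC)(C(C)C)[C@@H]2C(=O)C1 | intermediate
21 | (3R,3aR,8aR)-3-hydroxy-3-isopropyl-6,8a-dimethyl-1,2,3,3a,8,8a-hexahydroazulen-4(5H)-one | CC1=CC[C@@]2(C)CC[C@@](O)(C(C)C)[C@@H]2C(=O)C1 | intermediate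
22 | tetramethylammonium diacetoxy(hydrido)borate ester of the tertiary alkoxide of 21 | CC1=CC[C@@]2(C)CC[C@@](O[BH-](OC(C)=O)OC(C)=O)(C(C)C)[C@@H]2C(=O)C1.C[N+](C)(C)C | intermediate
23 | (3R,3aS,4S,8aR)-3-isopropyl-6,8a-dimethyl-1,2,3,3a,4,5,8,8a-octahydroazulene-3,4-diol | O[C@H]1CC(C)=CC[C@@]2(C)CC[C@@](O)(C(C)C)[C@H]12 | intermediate
24 | 3,4-dimethoxybenzoyl chloride | COc1ccc(C(=O)Cl)cc1OC | starting material
25 | (3R,3aS,4S,8aR)-3-hydroxy-3-isopropyl-6,8a-dimethyl-1,2,3,3a,4,5,8,8a-octahydroazulen-4-yl 3,4-dimethoxybenzoate | COc1ccc(C(=O)O[C@H]2CC(C)=CC[C@@]3(C)CC[C@@](O)(C(C)C)[C@H]23)cc1OC | target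

**Step count and risks**

Total step count: 16. Longest linear sequence: 16 steps (1 and 2 to 25; all other partners are commercial).

Steps most likely to fail:

Step 13. The hindered acyl rhodium hydride may lose CO before the hydride reaches the diene, or the diene may isomerise under the metal hydride. The fallback closes ring B by ring-closing metathesis instead of acyl transfer. It sets out from 12: reduction with i-Bu2AlH should give the primary alcohol F1, Dess–Martin oxidation the aldehyde F2, and addition of 2-methylallylmagnesium chloride (CH2=C(CH3)CH2MgCl) the homoallylic alcohol F3. Metathesis between the allyl group and the 1,1-disubstituted olefin with the second-generation Grubbs catalyst should then give the cycloheptenol F4 with the C6(CH3)=C7H olefin in place, and Dess–Martin oxidation returns to the route at 20.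

Step 7. Addition to the twisted tetrasubstituted enoate may be slow, the intermediate enolate may expel silanolate, or the methyl group may not discriminate well between the two ring faces. The fallback delivers the methyl carbon from the tertiary oxygen through a silicon tether (radical reductive methylation), so that the syn relation of CH3 and O follows from the tether. It sets out from 10: HF·pyridine should free the tertiary allylic alcohol F5, and (bromomethyl)chlorodimethylsilane with imidazole should give the bromomethylsilyl ether F6. Bu3SnH/AIBN generates the α-silyl radical, which should add 6-endo to the β-carbon of the enoate to give the bridged siloxane F7. Protodesilylation with n-Bu4NF in DMF at 70 °C should give the hydroxy ester F8. Silylation (Et3SiOTf, 2,6-lutidine) and NaOMe/MeOH equilibration of the ester-bearing carbon return to the route at 12.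

Step 15. Exchange of the hindered tertiary hydroxyl onto boron may be slow, so that undirected hydride attack from the open face erodes the facial selectivity. The fallback reduces in the opposite, chelation-controlled sense and inverts during esterification. It sets out from 21: Narasaka–Prasad reduction (Et2BOMe, NaBH4, THF/MeOH, −78 °C; external hydride attacks the boron chelate from the face away from the angular methyl group) should give the 4-epimeric syn-diol F9. Mitsunobu esterification with 3,4-dimethoxybenzoic acid (PPh3, DIAD) inverts C4 and returns to the route at 25.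

**Further compounds**

F1 | step 13 | [(1S,2R,5R)-5-allyl-2-isopropyl-5-methyl-2-(triethylsilyloxy)cyclopentyl]methanol | C=CC[C@@]1(C)CC[C@@](O[Si](CC)(CC)CC)(C(C)C)[C@@H]1CO
F2 | step 13 | (1R,2R,5R)-5-allyl-2-isopropyl-5-methyl-2-(triethylsilyloxy)cyclopentane-1-carbaldehyde | C=CC[C@@]1(C)CC[C@@](O[Si](CC)(CC)CC)(C(C)C)[C@@H]1C=O
F3 | step 13 | 1-[(1S,2R,5R)-5-allyl-2-isopropyl-5-methyl-2-(triethylsilyloxy)cyclopentyl]-3-methylbut-3-en-1-ol (carbinol epimers) | C=CC[C@@]1(C)CC[C@@](O[Si](CC)(CC)CC)(C(C)C)[C@@H]1C(O)CC(C)=C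
F4 | step 13 | (3R,3aS,8aR)-3-isopropyl-6,8a-dimethyl-3-(triethylsilyloxy)-1,2,3,3a,4,5,8,8a-octahydroazulen-4-ol (C4 epimers) | CC1=CC[C@@]2(C)CC[C@@](O[Si](CC)(CC)CC)(C(C)C)[C@@H]2C(O)C1
F5 | step 7 | methyl (5R)-2-allyl-5-hydroxy-5-isopropylcyclopent-1-ene-1-carboxylate | COC(=O)C1=C(CC=C)CC[C@@]1(O)C(C)C
F6 | step 7 | methyl (5R)-2-allyl-5-[(bromomethyl)dimethylsilyloxy]-5-isopropylcyclopent-1-ene-1-carboxylate | COC(=O)C1=C(CC=C)CC[C@@]1(O[Si](C)(C)CBr)C(C)C
F7 | step 7 | methyl 5-allyl-1-isopropyl-3,3-dimethyl-2-oxa-3-silabicyclo[3.2.1]octane-8-carboxylate (C8 epimers; bridgeheads fixed by the O–Si–CH2 bridge) | COC(=O)C1[C@@]2(CC=C)CC[C@@]1(O[Si](C)(C)C2)C(C)C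
F8 | step 7 | methyl (2R,5R)-2-allyl-5-hydroxy-5-isopropyl-2-methylcyclopentane-1-carboxylate (C1 epimers) | C=CC[C@@]1(C)CC[C@@](O)(C(C)C)C1C(=O)OC
F9 | step 15 | (3R,3aS,4R,8aR)-3-isopropyl-6,8a-dimethyl-1,2,3,3a,4,5,8,8a-octahydroazulene-3,4-diol | O[C@@H]1CC(C)=CC[C@@]2(C)CC[C@@](O)(C(C)C)[C@H]12
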